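**Retrosynthetic overview**
1. Target 22 ⇒ two late C–O acylations: C1–O angelate last, C4–O trimethoxybenzoate before it, on diol 16 (azulene numbering for all bicycles).
2. 16 ⇒ i-Pr–Ce addition to cis-hydroazulenone 15; 15 ⇒ formal conjugate hydration of dienone 13 (key C–O bond C4–O, set together with C3a–H).
3. 13 ⇒ dehydration of aldols 11; 11 ⇒ ring-closing metathesis of 10 (seven-membered ring formed second).
4. 10 ⇒ enone 6 + Me2CuLi + aldehyde 8 (quaternary C8a set anti to OTBS; cyclopentane carried from 1).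
5. 6 ⇒ Stork–Danheiser transposition of 4; 4 ⇒ enantioselective α′-oxygenation (first C–O bond, the only external source of chirality) of 3-ethoxycyclopentenone 1.

Assumption: 1, 7, 17 and 20 are bought; the (+)-oxaziridine (step 1) and (R,S)-Josiphos (step 7) are written for a sense of induction assumed by analogy, and the mirror-image reagent or ligand (both sold) is used if the sense proves opposite.

Step 1
Reactants: 1 3-ethoxycyclopent-2-en-1-one
Product: 4 (5S)-5-[(tert-butyldimethylsilyl)oxy]-3-ethoxycyclopent-2-en-1-one, via sodium dienolate 2 (not isolated), via sodium alkoxide 3 (not isolated)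
Conditions: NaHMDS, THF, −78 °C; (+)-[(8,8-dichlorocamphoryl)sulfonyl]oxaziridine, −78 °C; TBSOTf, −78 → 0 °C
Reagents that add atoms: (+)-[(8,8-dichlorocamphoryl)sulfonyl]oxaziridine, CC1(C)[C@@H]2CC[C@]13CS(=O)(=O)N4O[C@@]34C2(Cl)Cl; tert-butyldimethylsilyl triflate, CC(C)(C)[Si](C)(C)OS(=O)(=O)C(F)(F)F
Why: Proposed new method: reagent-controlled enantioselective α′-hydroxylation of a cross-conjugated vinylogous-ester dienolate with in-flask O-silylation, in which the kinetic enolate 2 attacks the oxaziridine oxygen in an open SN2-type transition state whose camphor and sulfonyl groups shield one enolate face so that the (S) C–O stereocentre is set, and silyl capture of alkoxide 3 before warming prevents enolisation and racemisation; the closest known reaction is the Davis asymmetric oxaziridine hydroxylation of simple ketone and ester enolates, not shown for α′-enolates of 3-alkoxyenones.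

Step 2
Reactants: 4 (5S)-5-[(tert-butyldimethylsilyl)oxy]-3-ethoxycyclopent-2-en-1-one
Product: 6 (4S)-4-[(tert-butyldimethylsilyl)oxy]-3-(prop-2-en-1-yl)cyclopent-2-en-1-one, via bromomagnesium alkoxide 5 (not isolated)
Conditions: allylMgBr, THF, −78 → 0 °C; then 1 M aq HCl, 0 °C
Reagents that add atoms: allylmagnesium bromide, C=CC[Mg]Br
Why: 1,2-Addition to the vinylogous-ester carbonyl and acid hydrolysis of the β-hydroxy enol ether (Stork–Danheiser transposition) move the carbonyl so that the untouched silyloxy stereocentre becomes the γ-carbon of a 3-allyl enone.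

Step 3
Reactants: 7 3-methylbut-3-en-1-ol
Product: 8 3-methylbut-3-enal
Conditions: Dess–Martin periodinane, NaHCO3, CH2Cl2, 0 °C; filtered and used at once as a CH2Cl2 solution
Reagents that add atoms: none
Why: Buffered Dess–Martin oxidation gives the β,γ-unsaturated aldehyde without migration of the double bond into conjugation and creates no stereocentre.

Step 4
Reactants: 6 (4S)-4-[(tert-butyldimethylsilyl)oxy]-3-(prop-2-en-1-yl)cyclopent-2-en-1-one; 8 3-methylbut-3-enal
Product: 10 (3R,4S)-4-[(tert-butyldimethylsilyl)oxy]-2-(1-hydroxy-3-methylbut-3-en-1-yl)-3-methyl-3-(prop-2-en-1-yl)cyclopentan-1-one (mixture of epimers at C2 and at the carbinol carbon), via lithium enolate 9 (not isolated)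
Conditions: Me2CuLi (from MeLi, CuI), Et2O, −78 → −30 °C; then 8, THF, −78 °C; aq NH4Cl
Reagents that add atoms: lithium dimethylcuprate, [Li+].C[Cu-]C
Why: Cuprate conjugate addition occurs anti to the γ-silyloxy group and so sets the quaternary centre (methyl trans to OTBS, allyl cis), and the regiodefined enolate is trapped by aldol addition (three-component coupling) whose two new centres are erased in step 6.

Step 5
Reactants: 10 (3R,4S)-4-[(tert-butyldimethylsilyl)oxy]-2-(1-hydroxy-3-methylbut-3-en-1-yl)-3-methyl-3-(prop-2-en-1-yl)cyclopentan-1-one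
Product: 11 (1S,8aR)-1-[(tert-butyldimethylsilyl)oxy]-4-hydroxy-6,8a-dimethyl-1,3a,4,5,8,8a-hexahydroazulen-3(2H)-one (mixture of epimers at C3a and C4)
Conditions: Grubbs II (5 mol %), CH2Cl2 (3 mM), 40 °C
Reagents that add atoms: none
Why: Ring-closing metathesis of the allyl and 2-methylallyl groups closes the trisubstituted cycloheptene for every diastereomer and touches no stereocentre.

Step 6
Reactants: 11 (1S,8aR)-1-[(tert-butyldimethylsilyl)oxy]-4-hydroxy-6,8a-dimethyl-1,3a,4,5,8,8a-hexahydroazulen-3(2H)-one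
Product: 13 (1S,8aR)-1-[(tert-butyldimethylsilyl)oxy]-6,8a-dimethyl-1,5,8,8a-tetrahydroazulen-3(2H)-one, via mesylate 12 (not isolated)
Conditions: MsCl, Et3N, CH2Cl2, −20 → 0 °C
Reagents that add atoms: none
Why: O-Mesylation and E1cB elimination through the ketone enolate converge all aldol diastereomers on one enone whose C3a=C4 geometry is fixed by the ring, while the mild amine base at low temperature is chosen to avoid moving the skipped diene into conjugation.

Step 7
Reactants: 13 (1S,8aR)-1-[(tert-butyldimethylsilyl)oxy]-6,8a-dimethyl-1,5,8,8a-tetrahydroazulen-3(2H)-one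
Product: 15 (1S,3aR,4R,8aR)-1-[(tert-butyldimethylsilyl)oxy]-4-hydroxy-6,8a-dimethyl-1,3a,4,5,8,8a-hexahydroazulen-3(2H)-one, via boryl ketone 14 (not isolated)
Conditions: CuCl (5 mol %), (R,S)-Josiphos (6 mol %), NaOtBu (8 mol %), B2pin2, MeOH, THF, 0 °C; then NaBO3·4H2O, THF/H2O, rt
Reagents that add atoms: sodium perborate, [Na+].[O-]B1OO1
Why: Ligand-controlled borylcupration puts boron on C4 from the face of the angular methyl, the copper enolate is protonated at C3a on the same face to give the cis ring fusion (expected, by analogy with hydrindanones, to be also the more stable fusion), and perborate replaces boron by oxygen with retention (asymmetric conjugate borylation–oxidation as a formal conjugate hydration).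

Step 8
Reactants: 15 (1S,3aR,4R,8aR)-1-[(tert-butyldimethylsilyl)oxy]-4-hydroxy-6,8a-dimethyl-1,3a,4,5,8,8a-hexahydroazulen-3(2H)-one
Product: 16 (1S,3S,3aR,4R,8aR)-1-[(tert-butyldimethylsilyl)oxy]-6,8a-dimethyl-3-(propan-2-yl)-1,2,3,3a,4,5,8,8a-octahydroazulene-3,4-diol
Conditions: i-PrMgCl, CeCl3, THF, −78 → 0 °C; aq NH4Cl
Reagents that add atoms: isopropylmagnesium chloride, CC(C)[Mg]Cl
Why: The weakly basic organocerium reagent (Imamoto conditions) adds to the hindered ketone from the convex face, anti to the seven-membered ring and the OTBS group, so the new tertiary hydroxyl is cis to OTBS.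

Step 9
Reactants: 16 (1S,3S,3aR,4R,8aR)-1-[(tert-butyldimethylsilyl)oxy]-6,8a-dimethyl-3-(propan-2-yl)-1,2,3,3a,4,5,8,8a-octahydroazulene-3,4-diol; 17 3,4,5-trimethoxybenzoyl chloride
Product: 18 (1S,3S,3aR,4R,8aR)-1-[(tert-butyldimethylsilyl)oxy]-3-hydroxy-6,8a-dimethyl-3-(propan-2-yl)-1,2,3,3a,4,5,8,8a-octahydroazulen-4-yl 3,4,5-trimethoxybenzoate
Conditions: Et3N, DMAP (cat.), CH2Cl2, 0 °C → rt
Reagents that add atoms: none
Why: DMAP-catalysed acylation occurs only at the secondary C4 hydroxyl because the tertiary hydroxyl is unreactive and C1–O is silylated, and no stereocentre is touched.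

Step 10
Reactants: 18 (1S,3S,3aR,4R,8aR)-1-[(tert-butyldimethylsilyl)oxy]-3-hydroxy-6,8a-dimethyl-3-(propan-2-yl)-1,2,3,3a,4,5,8,8a-octahydroazulen-4-yl 3,4,5-trimethoxybenzoate
Product: 19 (1S,3S,3aR,4R,8aR)-1,3-dihydroxy-6,8a-dimethyl-3-(propan-2-yl)-1,2,3,3a,4,5,8,8a-octahydroazulen-4-yl 3,4,5-trimethoxybenzoate
Conditions: HF·pyridine, pyridine, THF, 0 °C → rt
Reagents that add atoms: none
Why: Buffered fluoride desilylation frees the C1 hydroxyl without ester cleavage or acyl migration and with retention of configuration.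

Step 11
Reactants: 19 (1S,3S,3aR,4R,8aR)-1,3-dihydroxy-6,8a-dimethyl-3-(propan-2-yl)-1,2,3,3a,4,5,8,8a-octahydroazulen-4-yl 3,4,5-trimethoxybenzoate; 20 angelic acid
Product: 22 (1S,3S,3aR,4R,8aR)-3-hydroxy-6,8a-dimethyl-1-{[(2Z)-2-methylbut-2-enoyl]oxy}-3-(propan-2-yl)-1,2,3,3a,4,5,8,8a-octahydroazulen-4-yl 3,4,5-trimethoxybenzoate, via mixed anhydride 21 (not isolated)
Conditions: 20, 2,4,6-trichlorobenzoyl chloride, Et3N, toluene, rt; then 19, toluene, 80 °C
Reagents that add atoms: none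
Why: Yamaguchi-type acylation with the preformed angelic mixed anhydride, run without DMAP, esterifies the hindered secondary C1 hydroxyl (the tertiary one stays free) with retention at C1 and without Z→E isomerisation to the tiglate.

**Compound list**
1 | 3-ethoxycyclopent-2-en-1-one | CCOC1=CC(=O)CC1 | starting material
2 | sodium 4-ethoxycyclopenta-1,3-dien-2-olate (α′-dienolate of 1) | CCOC1=CC([O-])=CC1.[Na+] | intermediate (not isolated)
3 | sodium (1S)-4-ethoxy-2-oxocyclopent-3-en-1-olate | CCOC1=CC(=O)[C@@H]([O-])C1.[Na+] | intermediate (not isolated)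
4 | (5S)-5-[(tert-butyldimethylsilyl)oxy]-3-ethoxycyclopent-2-en-1-one | CCOC1=CC(=O)[C@@H](O[Si](C)(C)C(C)(C)C)C1 | intermediate
5 | bromomagnesium (5S)-5-[(tert-butyldimethylsilyl)oxy]-3-ethoxy-1-(prop-2-en-1-yl)cyclopent-2-en-1-olate (both C1 epimers) | CCOC1=CC([O-])(CC=C)[C@@H](O[Si](C)(C)C(C)(C)C)C1.[Mg+]Br | intermediate (not isolated)
6 | (4S)-4-[(tert-butyldimethylsilyl)oxy]-3-(prop-2-en-1-yl)cyclopent-2-en-1-one | C=CCC1=CC(=O)C[C@@H]1O[Si](C)(C)C(C)(C)C | intermediate
7 | 3-methylbut-3-en-1-ol | CC(=C)CCO | starting material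
8 | 3-methylbut-3-enal | CC(=C)CC=O | intermediate
9 | lithium (3R,4S)-4-[(tert-butyldimethylsilyl)oxy]-3-methyl-3-(prop-2-en-1-yl)cyclopent-1-en-1-olate | C=CC[C@@]1(C)[C@@H](O[Si](C)(C)C(C)(C)C)CC([O-])=C1.[Li+] | intermediate (not isolated)
10 | (3R,4S)-4-[(tert-butyldimethylsilyl)oxy]-2-(1-hydroxy-3-methylbut-3-en-1-yl)-3-methyl-3-(prop-2-en-1-yl)cyclopentan-1-one (epimers at C2 and the carbinol carbon) | C=CC[C@@]1(C)[C@@H](O[Si](C)(C)C(C)(C)C)CC(=O)C1C(O)CC(C)=C | intermediate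
11 | (1S,8aR)-1-[(tert-butyldimethylsilyl)oxy]-4-hydroxy-6,8a-dimethyl-1,3a,4,5,8,8a-hexahydroazulen-3(2H)-one (epimers at C3a and C4) | CC(C)(C)[Si](C)(C)O[C@H]1CC(=O)C2C(O)CC(C)=CC[C@@]12C | intermediate
12 | (1S,8aR)-1-[(tert-butyldimethylsilyl)oxy]-6,8a-dimethyl-3-oxo-1,2,3,3a,4,5,8,8a-octahydroazulen-4-yl methanesulfonate (epimers at C3a and C4) | CC(C)(C)[Si](C)(C)O[C@H]1CC(=O)C2C(OS(C)(=O)=O)CC(C)=CC[C@@]12C | intermediate (not isolated)
13 | (1S,8aR)-1-[(tert-butyldimethylsilyl)oxy]-6,8a-dimethyl-1,5,8,8a-tetrahydroazulen-3(2H)-one | CC(C)(C)[Si](C)(C)O[C@H]1CC(=O)C2=CCC(C)=CC[C@@]12C | intermediate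
14 | (1S,3aS,4R,8aR)-1-[(tert-butyldimethylsilyl)oxy]-6,8a-dimethyl-4-(4,4,5,5-tetramethyl-1,3,2-dioxaborolan-2-yl)-1,3a,4,5,8,8a-hexahydroazulen-3(2H)-one | CC(C)(C)[Si](C)(C)O[C@H]1CC(=O)[C@H]2[C@H](B3OC(C)(C)C(C)(C)O3)CC(C)=CC[C@@]12C | intermediate (not isolated)
15 | (1S,3aR,4R,8aR)-1-[(tert-butyldimethylsilyl)oxy]-4-hydroxy-6,8a-dimethyl-1,3a,4,5,8,8a-hexahydroazulen-3(2H)-one | CC(C)(C)[Si](C)(C)O[C@H]1CC(=O)[C@H]2[C@H](O)CC(C)=CC[C@@]12C | intermediate
16 | (1S,3S,3aR,4R,8aR)-1-[(tert-butyldimethylsilyl)oxy]-6,8a-dimethyl-3-(propan-2-yl)-1,2,3,3a,4,5,8,8a-octahydroazulene-3,4-diol | CC(C)(C)[Si](C)(C)O[C@H]1C[C@](O)(C(C)C)[C@H]2[C@H](O)CC(C)=CC[C@@]12C | intermediate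
17 | 3,4,5-trimethoxybenzoyl chloride | COc1cc(cc(OC)c1OC)C(Cl)=O | starting material
18 | (1S,3S,3aR,4R,8aR)-1-[(tert-butyldimethylsilyl)oxy]-3-hydroxy-6,8a-dimethyl-3-(propan-2-yl)-1,2,3,3a,4,5,8,8a-octahydroazulen-4-yl 3,4,5-trimethoxybenzoate | CC(C)(C)[Si](C)(C)O[C@H]1C[C@](O)(C(C)C)[C@H]2[C@H](OC(=O)c3cc(OC)c(OC)c(OC)c3)CC(C)=CC[C@@]12C | intermediate
19 | (1S,3S,3aR,4R,8aR)-1,3-dihydroxy-6,8a-dimethyl-3-(propan-2-yl)-1,2,3,3a,4,5,8,8a-octahydroazulen-4-yl 3,4,5-trimethoxybenzoate | O[C@H]1C[C@](O)(C(C)C)[C@H]2[C@H](OC(=O)c3cc(OC)c(OC)c(OC)c3)CC(C)=CC[C@@]12C | intermediate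
20 | angelic acid, (2Z)-2-methylbut-2-enoic acid | C/C=C(/C)C(=O)O | starting material
21 | (2Z)-2-methylbut-2-enoic 2,4,6-trichlorobenzoic anhydride | C/C=C(/C)C(=O)OC(=O)c1c(Cl)cc(Cl)cc1Cl | intermediate (not isolated)
22 | (1S,3S,3aR,4R,8aR)-3-hydroxy-6,8a-dimethyl-1-{[(2Z)-2-methylbut-2-enoyl]oxy}-3-(propan-2-yl)-1,2,3,3a,4,5,8,8a-octahydroazulen-4-yl 3,4,5-trimethoxybenzoate (CNP0112256.1) | C/C=C(/C)C(=O)O[C@H]1C[C@](O)(C(C)C)[C@H]2[C@H](OC(=O)c3cc(OC)c(OC)c(OC)c3)CC(C)=CC[C@@]12C | target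

**Step count and risks**
Total steps: 11. Longest linear sequence: 10 (steps 1, 2, 4–11; step 3 is a one-step side branch).

Most likely to fail:

Step 1 (the proposed new step; ee and yield are untested on this enolate class). The fallback uses known reactions, sets out from 1 and returns at 4. Mn(OAc)3 in refluxing benzene gives racemic 5-acetoxy-3-ethoxycyclopent-2-en-1-one F1 by α′-acetoxylation. Lipase-mediated enantioselective hydrolysis (kinetic resolution, pH 7 buffer) gives (5S)-3-ethoxy-5-hydroxycyclopent-2-en-1-one F2, separated from the unreacted acetate; if the enzyme prefers the other enantiomer, the recovered (S)-acetate is cleaved with K2CO3/MeOH to the same alcohol. TBSCl/imidazole then gives 4.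

Step 7 (the ligand may not deliver boron to the methyl face of C4; the skipped dienone 13 is also isomerisation-prone). The fallback sets the C4 centre by hydroxyl-directed reduction instead, sets out from 13 and returns at 16. Borylation with an achiral catalyst (CuCl, Xantphos, NaOtBu, B2pin2, MeOH) and NaBO3 oxidation give the cis-fused hydroxy ketone as a C4 epimer mixture F3. i-PrMgCl/CeCl3 gives the diol mixture F4. Dess–Martin oxidation of the secondary alcohol gives the single β-hydroxy ketone F5. Me4NBH(OAc)3 in MeCN/AcOH at −20 °C (Evans–Saksena) delivers hydride from the C3–O-bound borohydride to the carbonyl face syn to C3–O and gives 16.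

Step 11 (hindered neopentylic hydroxyl; risk of tiglate formation). The fallback builds the Z-alkene on the ester, sets out from 19 and returns at 22. DCC/DMAP esterification of the C1 hydroxyl with 2-(diphenoxyphosphoryl)propanoic acid gives (1S,3S,3aR,4R,8aR)-1-{[2-(diphenoxyphosphoryl)propanoyl]oxy}-3-hydroxy-6,8a-dimethyl-3-(propan-2-yl)-1,2,3,3a,4,5,8,8a-octahydroazulen-4-yl 3,4,5-trimethoxybenzoate F6. An Ando-type Z-selective Horner–Wadsworth–Emmons reaction with acetaldehyde (NaH, THF, −78 °C) then gives 22.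

**Further compounds**
F1 | step 1 | rac-5-acetoxy-3-ethoxycyclopent-2-en-1-one | CCOC1=CC(=O)C(OC(C)=O)C1
F2 | step 1 | (5S)-3-ethoxy-5-hydroxycyclopent-2-en-1-one | CCOC1=CC(=O)[C@@H](O)C1
F3 | step 7 | (1S,3aR,8aR)-1-[(tert-butyldimethylsilyl)oxy]-4-hydroxy-6,8a-dimethyl-1,3a,4,5,8,8a-hexahydroazulen-3(2H)-one (C4 epimer mixture) | CC(C)(C)[Si](C)(C)O[C@H]1CC(=O)[C@H]2C(O)CC(C)=CC[C@@]12C
F4 | step 7 | (1S,3S,3aR,8aR)-1-[(tert-butyldimethylsilyl)oxy]-6,8a-dimethyl-3-(propan-2-yl)-1,2,3,3a,4,5,8,8a-octahydroazulene-3,4-diol (C4 epimer mixture) | CC(C)(C)[Si](C)(C)O[C@H]1C[C@](O)(C(C)C)[C@H]2C(O)CC(C)=CC[C@@]12C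
F5 | step 7 | (1S,3S,3aS,8aR)-1-[(tert-butyldimethylsilyl)oxy]-3-hydroxy-6,8a-dimethyl-3-(propan-2-yl)-2,3,3a,5,8,8a-hexahydroazulen-4(1H)-one | CC(C)(C)[Si](C)(C)O[C@H]1C[C@](O)(C(C)C)[C@H]2C(=O)CC(C)=CC[C@@]12C
F6 | step 11 | (1S,3S,3aR,4R,8aR)-1-{[2-(diphenoxyphosphoryl)propanoyl]oxy}-3-hydroxy-6,8a-dimethyl-3-(propan-2-yl)-1,2,3,3a,4,5,8,8a-octahydroazulen-4-yl 3,4,5-trimethoxybenzoate (both epimers at the phosphonate carbon) | CC(C(=O)O[C@H]1C[C@](O)(C(C)C)[C@H]2[C@H](OC(=O)c3cc(OC)c(OC)c(OC)c3)CC(C)=CC[C@@]12C)P(=O)(Oc1ccccc1)Oc1ccccc1
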